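Slowness opened the meeting. The first speaker noted that in the north run the fraction of starting material left shrank by a steady 0.299 d⁻¹, and in the north-west run by 0.785 d⁻¹. That is 2.63 times as fast for 4.00 times the catalyst, a smaller gain than the gain in loading.

| setting | north | north-west | flask |
|---|---|---|---|
| starting material | 10 mM | 10 mM | 10 mM |
| reagent | 1 equiv | 1 equiv | 1.00 equiv |
| catalyst | 2.5 mol% | 10 mol% | 5 mol% |
| remark | run made earlier | run made earlier |  |

| run | time / d | target / % | starting material / % |
|---|---|---|---|
| north | 1.04 | 6.4 | 73.1 |
| north | 2.08 | 18.2 | 53.3 |
| north | 3.00 | 26.9 | 39.8 |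
| north | 4.00 | 37.8 | 29.7 |
| north | 5.00 | 47.1 | 22.3 |
| north | 6.00 | 53.7 | 16.6 |
| north-west | 0.417 | 6.4 | 70.5 |
| north-west | 1.25 | 31.8 | 37.2 |
| north-west | 2.00 | 48.4 | 20.8 |
| north-west | 3.00 | 64.0 | 10.2 |
| north-west | 5.00 | 79.0 | 2.0 |
| north-west | 6.00 | 82.6 | 0.9 |

(standard deviation of a reading: 0.5 percentage points)

- steps that have been proposed: starting material + catalyst -> catalyst + intermediate; 2 catalyst <-> resting dimer; reagent + catalyst + intermediate -> catalyst + target
- no earlier run changes the charge of reagent; that part of a forecast is a guess

* apparent order in reagent when 10% of the starting material are converted (percent change of the rate of making target for one percent more reagent charged)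
* apparent order in catalyst when 10% of the starting material are converted (percent change of the rate of making target for one percent more catalyst charged)

The second speaker proposed a scale with two ends. Under the proposed steps, catalyst wholly free counts one, and catalyst nearly wholly in the resting dimer (the resting state) counts 0.5. The reading on that scale is the catalyst exponent 0.696, the percent change in speed for one percent more catalyst. It lies above the lower end and below the upper.

The first speaker added that this flask has twice the north loading and half the north-west loading, so the exponent read across the pair belongs at its loading. On that reckoning, the chair expected an order in catalyst near 0.696 and a shrinking of 0.485 d⁻¹ in the flask. No run had varied the reagent, so any figure for it was a guess.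

The forecast, close to the chair on catalyst, gave 0.92 for reagent and 0.69 for catalyst, starting from the remark that “Fourfold catalyst gives only 2.6-fold rate”.

The flask gives 0.92 in reagent and 0.72 in catalyst.

    starting material + catalyst → catalyst + intermediate (k = 79.0 M⁻¹ h⁻¹)
    2 catalyst ⇌ resting dimer (K = 1900 M⁻¹, k = 500 M⁻¹ h⁻¹)
    reagent + catalyst + intermediate → catalyst + target (k = 13000 M⁻² h⁻¹)

At 1.00 d the flask holds 50.9% of its catalyst free and 49.1% in the resting dimer. The exponent, used once more through 0.485 d⁻¹, puts the starting material left at 5.00 d at 8.85%, and the flask holds 8.78%.

All runs are calculated with made-up constants; scatter was added.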